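**Strategy.** The flavanone is cut through ring C at O1–C2 and C3–C4. O1, C8a, C4a and C4 are a latent 1-oxadiene: ionising the acetal of a salicylaldehyde gives a 4-methoxy ortho-quinone methide cation, while C2–C3 together with ring B map onto 4-methoxystyrene. A chiral Brønsted acid-catalysed inverse-demand oxa-[4+2] cycloaddition therefore closes ring C, sets C2 and delivers C4 as an ionisable ether, one hydrolysis and one oxidation away from the ketone. The diene precursor is the fully substituted ring A aldehyde 2-hydroxy-5-methyl-3-prenyl-4,6-bis(triisopropylsilyloxy)benzaldehyde: only O1 is free, and silyl ethers replace acetal-type protection, which could ionise or attack C4 under the acid.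

Key step: step 7

**Assumptions and design remarks**
- Flavan numbering is used from the cycloadduct onward (ring A = benzo ring, ring B = anisyl ring, ring C = pyran ring).
- The target is the (2S)-flavanone. The 2,4-cis cycloadduct with 2S is (2S,4S).
- Triisopropylsilyl ethers are chosen for O5 and O7. An acetal-type ether ortho to the ionising carbon could itself ionise under the acid or close onto C4 to give a 1,3-benzodioxine. Silyl ethers also allow the final unmasking with buffered fluoride instead of mineral acid, which could add O7–H across the prenyl alkene.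
- The C4 methyl ether is taken to the ketone by solvolysis and alcohol oxidation, not by quinone hydride abstraction. Next to the peri O5 substituent the 4-methoxy group should sit pseudo-axial, leaving H4 poorly aligned, and the prenyl CH2 is a competing hydride donor.
- Assumption: the sense of induction of the chiral acid is not predicted. The catalyst antipode that gives 2S is fixed by experiment.

**Route**

Step 1
Reactants: 1 2-methylresorcinol
Product: 2 2-methyl-1,3-bis(triisopropylsilyloxy)benzene
Conditions: i-Pr3SiCl (2.3 equiv), imidazole, DMF, 40 °C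
Reagents that add atoms: triisopropylsilyl chloride, CC(C)[Si](Cl)(C(C)C)C(C)C
Why: Imidazole-assisted O-silylation of both phenols (silyl ether formation) should give ethers that withstand the acid, base and heat of every later step and leave with fluoride at the end.

Step 2
Reactants: 2 2-methyl-1,3-bis(triisopropylsilyloxy)benzene
Product: 4 4-methyl-3,5-bis(triisopropylsilyloxy)phenol, via aryl pinacol boronate 3 (not isolated)
Conditions: [Ir(OMe)(cod)]2 (1.5 mol%), 4,4'-di-tert-butyl-2,2'-bipyridine (3 mol%), B2pin2 (1.0 equiv), THF, 80 °C; then KHSO5 (as 2KHSO5·KHSO4·K2SO4), acetone/H2O, 25 °C; NaHSO3 quench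
Reagents that add atoms: potassium peroxymonosulfate, [K+].[O-]S(=O)(=O)OO (phenol oxygen); bis(pinacolato)diboron, CC1(C)OB(OC1(C)C)B1OC(C)(C)C(C)(C)O1 (boron of 3 only)
Why: Sterically governed iridium-catalysed aromatic C–H borylation should take the only C–H without an ortho substituent (para to the methyl), and boronate oxidation with 1,2-aryl migration then gives the symmetric phenol.

Step 3
Reactants: 5 2-methylbut-3-en-2-ol
Product: 6 tert-butyl 2-methylbut-3-en-2-yl carbonate
Conditions: n-BuLi, THF, −78 °C; then Boc2O, −78 → 25 °C; aq NH4Cl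
Reagents that add atoms: di-tert-butyl dicarbonate, CC(C)(C)OC(=O)OC(=O)OC(C)(C)C
Why: Acylation of the lithium alkoxide of a tertiary alcohol by the dicarbonate (mixed carbonate formation) is a standard way to tertiary allylic carbonates.

Step 4
Reactants: 4 4-methyl-3,5-bis(triisopropylsilyloxy)phenol; 6 tert-butyl 2-methylbut-3-en-2-yl carbonate
Product: 7 2-methyl-5-(2-methylbut-3-en-2-yloxy)-1,3-bis(triisopropylsilyloxy)benzene
Conditions: Pd(PPh3)4 (3 mol%), THF, 0 °C
Reagents that add atoms: none
Why: In this decarboxylative Tsuji–Trost O-allylation the released tert-butoxide deprotonates the phenol, and under kinetic control at low temperature the phenoxide should attack the 1,1-dimethylallyl palladium cation at its more substituted terminus to give the tertiary ether.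

Step 5
Reactants: 7 2-methyl-5-(2-methylbut-3-en-2-yloxy)-1,3-bis(triisopropylsilyloxy)benzene
Product: 8 4-methyl-2-(3-methylbut-2-enyl)-3,5-bis(triisopropylsilyloxy)phenol
Conditions: PhNEt2, 140 °C
Reagents that add atoms: none
Why: Aromatic Claisen rearrangement (a [3,3]-sigmatropic shift) of the 1,1-dimethylallyl ether should deliver the allyl unit with allylic inversion to one of two equivalent ortho carbons, the para position being blocked by methyl and the basic solvent suppressing ionisation to isoprene.

Step 6
Reactants: 8 4-methyl-2-(3-methylbut-2-enyl)-3,5-bis(triisopropylsilyloxy)phenol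
Product: 9 2-hydroxy-5-methyl-3-(3-methylbut-2-enyl)-4,6-bis(triisopropylsilyloxy)benzaldehyde
Conditions: MgCl2, Et3N, (CH2O)n, THF, 65 °C; cold dilute HCl work-up
Reagents that add atoms: paraformaldehyde (as formaldehyde), C=O
Why: In the Casnati–Skattebøl ortho-formylation the magnesium phenoxide delivers formaldehyde to the only free ring carbon and a second formaldehyde oxidises the benzylic alkoxide to the aldehyde, under basic conditions that spare the prenyl group and the silyl ethers.

Step 7
Reactants: 9 2-hydroxy-5-methyl-3-(3-methylbut-2-enyl)-4,6-bis(triisopropylsilyloxy)benzaldehyde; 10 4-methoxystyrene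
Product: 13 (2S,4S)-4-methoxy-2-(4-methoxyphenyl)-6-methyl-8-(3-methylbut-2-enyl)-5,7-bis(triisopropylsilyloxy)chroman, via dimethyl acetal 11 (not isolated), via O-protonated methoxy ortho-quinone methide 12 (not isolated)
Conditions: HC(OMe)3 (1.5 equiv), chiral imidodiphosphorimidate acid (two 3,3'-diaryl-1,1'-bi-2-naphthol units, N–SO2CF3 groups; 5 mol%), 10 (2 equiv, slow addition), CH2Cl2, −40 °C; Et3N quench
Reagents that add atoms: trimethyl orthoformate, COC(OC)OC
Why: Proposed new method: the acid and trimethyl orthoformate turn 9 into acetal 11, loss of methanol gives cation 12 bound to the chiral anion through the O1–H hydrogen bond, and the CH2 terminus of 10 adds to C4 while O1 captures the emerging 4-methoxybenzylic cation at C2 in an asynchronous inverse-electron-demand oxa-Diels–Alder reaction. The closest known reaction types are the achiral acid-catalysed three-component assembly of 4-alkoxyflavans from salicylaldehydes, orthoformates and styrenes and the chiral Brønsted acid-catalysed cycloadditions of ortho-quinone methides or oxocarbenium ions with styrenes; the enantioselective intermolecular use of an alkoxy ortho-quinone methide is the untested part. Ring C closes in the [4+2] mode, with O1–C8a–C4a–C4 as the four-atom component and C2–C3 as the two-atom component, the O1–C2 bond forming last as a six-membered closure onto the benzylic cation. C2 is set by the catalyst, whose confined anion leaves one face of the hydrogen-bonded ion pair open for the ring closure (the antipode that gives 2S is used), and C4 follows from the transition state that places the methoxy and anisyl groups cis, an outcome that is erased later. Regiochemistry comes from the polarisation of 10 (nucleophilic CH2, anisyl-stabilised cation), and chemoselectivity from the precursor: O1 is the only free oxygen, the silyl ethers at O5 and O7 can neither ionise nor add to C4, and at −40 °C the acetal should ionise far faster than the prenyl alkene is protonated. Since only C2 survives, C4 epimers are carried on together only if they show the same induction at C2; otherwise the cis isomer is purified first.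

Step 8
Reactants: 13 (2S,4S)-4-methoxy-2-(4-methoxyphenyl)-6-methyl-8-(3-methylbut-2-enyl)-5,7-bis(triisopropylsilyloxy)chroman
Product: 14 (2S)-2-(4-methoxyphenyl)-6-methyl-8-(3-methylbut-2-enyl)-5,7-bis(triisopropylsilyloxy)chroman-4-ol (mixture of C4 epimers)
Conditions: TsOH·H2O (5 mol%), THF/H2O (4:1), 0 → 25 °C; NaHCO3 quench
Reagents that add atoms: water, O
Why: C4 carries two ortho and one para oxygen donor, so the benzylic methyl ether should ionise under mild acid and be captured by water (SN1 solvolysis) without touching C2, the silyl ethers or the prenyl group.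

Step 9
Reactants: 14 (2S)-2-(4-methoxyphenyl)-6-methyl-8-(3-methylbut-2-enyl)-5,7-bis(triisopropylsilyloxy)chroman-4-ol
Product: 15 (2S)-2-(4-methoxyphenyl)-6-methyl-8-(3-methylbut-2-enyl)-5,7-bis(triisopropylsilyloxy)chroman-4-one
Conditions: Dess–Martin periodinane, NaHCO3, CH2Cl2, 0 → 25 °C
Reagents that add atoms: none
Why: Buffered Dess–Martin oxidation of a secondary benzylic alcohol should converge both C4 epimers on one ketone and leave the prenyl alkene, the silyl ethers and C2 untouched.

Step 10
Reactants: 15 (2S)-2-(4-methoxyphenyl)-6-methyl-8-(3-methylbut-2-enyl)-5,7-bis(triisopropylsilyloxy)chroman-4-one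
Product: 16 (2S)-5,7-dihydroxy-2-(4-methoxyphenyl)-6-methyl-8-(3-methylbut-2-enyl)chroman-4-one
Conditions: Bu4NF, AcOH (1:1, 2.5 equiv), THF, 0 °C
Reagents that add atoms: none
Why: Fluoride cleavage of the aryl silyl ethers (desilylation) buffered by acetic acid should avoid base-induced opening of ring C to the chalcone, which would racemise C2, and uses no acid that could cyclise the prenyl group onto O7.

**Compound list**

1 | 2-methylresorcinol | Cc1c(O)cccc1O | starting material
2 | 2-methyl-1,3-bis(triisopropylsilyloxy)benzene | Cc1c(O[Si](C(C)C)(C(C)C)C(C)C)cccc1O[Si](C(C)C)(C(C)C)C(C)C | intermediate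
3 | 2-[4-methyl-3,5-bis(triisopropylsilyloxy)phenyl]-4,4,5,5-tetramethyl-1,3,2-dioxaborolane | Cc1c(O[Si](C(C)C)(C(C)C)C(C)C)cc(B2OC(C)(C)C(C)(C)O2)cc1O[Si](C(C)C)(C(C)C)C(C)C | intermediate (not isolated)
4 | 4-methyl-3,5-bis(triisopropylsilyloxy)phenol | Cc1c(O[Si](C(C)C)(C(C)C)C(C)C)cc(O)cc1O[Si](C(C)C)(C(C)C)C(C)C | intermediate
5 | 2-methylbut-3-en-2-ol | C=CC(C)(C)O | starting material
6 | tert-butyl 2-methylbut-3-en-2-yl carbonate | C=CC(C)(C)OC(=O)OC(C)(C)C | intermediate
7 | 2-methyl-5-(2-methylbut-3-en-2-yloxy)-1,3-bis(triisopropylsilyloxy)benzene | C=CC(C)(C)Oc1cc(O[Si](C(C)C)(C(C)C)C(C)C)c(C)c(O[Si](C(C)C)(C(C)C)C(C)C)c1 | intermediate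
8 | 4-methyl-2-(3-methylbut-2-enyl)-3,5-bis(triisopropylsilyloxy)phenol | CC(C)=CCc1c(O)cc(O[Si](C(C)C)(C(C)C)C(C)C)c(C)c1O[Si](C(C)C)(C(C)C)C(C)C | intermediate
9 | 2-hydroxy-5-methyl-3-(3-methylbut-2-enyl)-4,6-bis(triisopropylsilyloxy)benzaldehyde | O=Cc1c(O)c(CC=C(C)C)c(O[Si](C(C)C)(C(C)C)C(C)C)c(C)c1O[Si](C(C)C)(C(C)C)C(C)C | intermediate (key-step precursor)
10 | 4-methoxystyrene | C=Cc1ccc(OC)cc1 | starting material
11 | 2-(dimethoxymethyl)-4-methyl-6-(3-methylbut-2-enyl)-3,5-bis(triisopropylsilyloxy)phenol | COC(OC)c1c(O)c(CC=C(C)C)c(O[Si](C(C)C)(C(C)C)C(C)C)c(C)c1O[Si](C(C)C)(C(C)C)C(C)C | intermediate (not isolated)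
12 | O-protonated 4-methoxy ortho-quinone methide (aryl methoxycarbenium ion, paired with the catalyst anion) | C[O+]=Cc1c(O)c(CC=C(C)C)c(O[Si](C(C)C)(C(C)C)C(C)C)c(C)c1O[Si](C(C)C)(C(C)C)C(C)C | intermediate (not isolated)
13 | (2S,4S)-4-methoxy-2-(4-methoxyphenyl)-6-methyl-8-(3-methylbut-2-enyl)-5,7-bis(triisopropylsilyloxy)chroman (2,4-cis) | COc1ccc([C@@H]2C[C@H](OC)c3c(O[Si](C(C)C)(C(C)C)C(C)C)c(C)c(O[Si](C(C)C)(C(C)C)C(C)C)c(CC=C(C)C)c3O2)cc1 | intermediate (key-step product)
14 | (2S)-2-(4-methoxyphenyl)-6-methyl-8-(3-methylbut-2-enyl)-5,7-bis(triisopropylsilyloxy)chroman-4-ol, C4 epimers | COc1ccc([C@@H]2CC(O)c3c(O[Si](C(C)C)(C(C)C)C(C)C)c(C)c(O[Si](C(C)C)(C(C)C)C(C)C)c(CC=C(C)C)c3O2)cc1 | intermediate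
15 | (2S)-2-(4-methoxyphenyl)-6-methyl-8-(3-methylbut-2-enyl)-5,7-bis(triisopropylsilyloxy)chroman-4-one | COc1ccc([C@@H]2CC(=O)c3c(O[Si](C(C)C)(C(C)C)C(C)C)c(C)c(O[Si](C(C)C)(C(C)C)C(C)C)c(CC=C(C)C)c3O2)cc1 | intermediate
16 | (2S)-5,7-dihydroxy-2-(4-methoxyphenyl)-6-methyl-8-(3-methylbut-2-enyl)chroman-4-one | COc1ccc([C@@H]2CC(=O)c3c(O)c(C)c(O)c(CC=C(C)C)c3O2)cc1 | target

**Step count and risk**

Total step count: 10. Longest linear sequence: 9 (steps 1, 2 and 4 to 10; step 3 is a side branch).

Steps most likely to fail:

1. Step 7. Several processes may go wrong: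
   - facial discrimination at C2 may be insufficient, or acid-promoted reopening of the O1–C2 bond may erode it;
   - the styrene may oligomerise cationically;
   - O1–H may add across the prenyl alkene before the acetal ionises;
   - the product may re-ionise at C4 and be alkylated by a second styrene;
   - the crowded ion pair may not fit the confined catalyst.

   The fallback uses known chemistry only, sets out from 9 and returns at 15. Addition of MeMgBr (THF, 0 °C) to 9 gives the benzylic alcohol 2-(1-hydroxyethyl)-4-methyl-6-(3-methylbut-2-enyl)-3,5-bis(triisopropylsilyloxy)phenol F1, which is oxidised without purification (MnO2, CH2Cl2) to the acetophenone 1-[2-hydroxy-5-methyl-3-(3-methylbut-2-enyl)-4,6-bis(triisopropylsilyloxy)phenyl]ethanone F2. Condensation with N,N-dimethylformamide dimethyl acetal (COC(OC)N(C)C; toluene, 90 °C) gives the enaminone (E)-3-(dimethylamino)-1-[2-hydroxy-5-methyl-3-(3-methylbut-2-enyl)-4,6-bis(triisopropylsilyloxy)phenyl]prop-2-en-1-one F3. Brief acid treatment (TsOH·H2O, CH2Cl2, 25 °C) closes it with loss of dimethylamine to the chromone 6-methyl-8-(3-methylbut-2-enyl)-5,7-bis(triisopropylsilyloxy)chromen-4-one F4. Enantioselective conjugate addition of 4-methoxyphenylboronic acid (COc1ccc(B(O)O)cc1) then gives 15 and bypasses steps 7 to 9. Its conditions are Pd(OCOCF3)2, the tert-butyl pyridine-oxazoline ligand antipode that gives 2S, NH4PF6, H2O, ClCH2CH2Cl, 60 °C.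

2. Step 8. The C4 cation may lose H3 to give the flav-3-ene instead of being captured by water, or the exchange may stall. The fallback sets out from 13 and returns at 15 in one operation: DDQ (1.3 equiv) in CH2Cl2/pH 7 buffer at 0 °C should abstract hydride from C4 and the resulting methoxycarbenium ion should be hydrolysed to the ketone. This fallback makes no new compound (F0) and also bypasses step 9.

3. Step 4. The phenoxide may attack the less substituted allyl terminus, or zerovalent palladium may re-ionise the tertiary ether and isomerise it to the linear prenyl ether, which would rearrange to the wrong (1,1-dimethylallyl) isomer in step 5. The fallback sets out from 4 and returns at 7. Copper-catalysed substitution with 3-chloro-3-methylbut-1-yne (CC(C)(Cl)C#C; K2CO3, KI, CuI, acetone, 50 °C) gives the propargyl ether 2-methyl-5-(2-methylbut-3-yn-2-yloxy)-1,3-bis(triisopropylsilyloxy)benzene F5. Semihydrogenation (H2, Pd/CaCO3 poisoned with Pb(OAc)2, quinoline, EtOAc) then gives 7.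

Further compounds
F1 | step 7 | 2-(1-hydroxyethyl)-4-methyl-6-(3-methylbut-2-enyl)-3,5-bis(triisopropylsilyloxy)phenol (racemic at the carbinol) | CC(O)c1c(O)c(CC=C(C)C)c(O[Si](C(C)C)(C(C)C)C(C)C)c(C)c1O[Si](C(C)C)(C(C)C)C(C)C
F2 | step 7 | 1-[2-hydroxy-5-methyl-3-(3-methylbut-2-enyl)-4,6-bis(triisopropylsilyloxy)phenyl]ethanone | CC(=O)c1c(O)c(CC=C(C)C)c(O[Si](C(C)C)(C(C)C)C(C)C)c(C)c1O[Si](C(C)C)(C(C)C)C(C)C
F3 | step 7 | (E)-3-(dimethylamino)-1-[2-hydroxy-5-methyl-3-(3-methylbut-2-enyl)-4,6-bis(triisopropylsilyloxy)phenyl]prop-2-en-1-one | CN(C)/C=C/C(=O)c1c(O)c(CC=C(C)C)c(O[Si](C(C)C)(C(C)C)C(C)C)c(C)c1O[Si](C(C)C)(C(C)C)C(C)C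
F4 | step 7 | 6-methyl-8-(3-methylbut-2-enyl)-5,7-bis(triisopropylsilyloxy)chromen-4-one | O=c1ccoc2c(CC=C(C)C)c(O[Si](C(C)C)(C(C)C)C(C)C)c(C)c(O[Si](C(C)C)(C(C)C)C(C)C)c12
F0 | step 8 | none | none
F5 | step 4 | 2-methyl-5-(2-methylbut-3-yn-2-yloxy)-1,3-bis(triisopropylsilyloxy)benzene | C#CC(C)(C)Oc1cc(O[Si](C(C)C)(C(C)C)C(C)C)c(C)c(O[Si](C(C)C)(C(C)C)C(C)C)c1
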